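(The runs were generated by integration with constants of no real substance; the scatter is artificial.)

3 questions are asked, and two chemists read the same 2 runs differently.

| flask | electrophile | nucleophile | free base | scavenger | remark | time |
|---|---|---|---|---|---|---|
| eta | 12 mM | 1.1 equiv | 2 equiv | 0.50 equiv | run made earlier |  |
| theta | 12 mM | 1.1 equiv | 2.7 equiv | 0.50 equiv | run made earlier |  |
| amber | 12 mM | 1.10 equiv | 3.90 equiv | 0.500 equiv |  | 40 h |
| grey | 12 mM | 1.10 equiv | 3.00 equiv | 0.500 equiv |  | 40 h |

| run | time / h | electrophile / % | target / % |
|---|---|---|---|
| eta | 1.50 | 37.2 | 61.8 |
| eta | 2.50 | 26.0 | 73.9 |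
| eta | 4.00 | 18.2 | 81.8 |
| eta | 8.00 | 8.1 | 90.5 |
| eta | 12.0 | 5.5 | 95.6 |
| eta | 20.0 | 2.3 | 98.4 |
| theta | 1.33 | 40.6 | 59.7 |
| theta | 4.00 | 16.2 | 83.1 |
| theta | 8.00 | 9.3 | 92.3 |
| theta | 10.0 | 8.0 | 92.8 |
| theta | 15.0 | 4.8 | 96.8 |
| theta | 20.0 | 2.2 | 97.6 |

(each reading ± 1 percentage point)

- part of the electrophile that has reacted at the end, amber
- part of the electrophile that has reacted at the end, grey
- what raising the equivalents of free base from its lowest to its highest value here does to the part of the electrophile that has reacted (changes below 5 percentage points count as none) (no change / it falls / it rises)

- the numbers in the tables scatter by 1 percentage point (one standard deviation)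

The first chemist holds the base view. Free base is charged in excess, so more of it should carry the reaction further. She points to 4.00 h. Eta, with 2 equiv of free base, has 18.2% electrophile left. Theta, with 2.7 equiv, has 16.2%. That is a gap of 2 percentage points.

The second chemist holds the charge view, and I side with him. At 20.0 h the same gap is 0.1 points, against a scatter of 1 point. So he counts something else: the spare nucleophile, meaning the nucleophile charge minus the electrophile charge, as a fraction of the electrophile charge. It is 0.100 in amber and in grey. The nucleophile charge is larger than the electrophile charge, so the electrophile is the limiting reagent. The crossing lies at a spare of zero. His rule assumes that one nucleophile takes one electrophile and that nothing else takes either. Below the crossing, the electrophile left at the stop equals the shortfall. Above it, the nucleophile left is the spare, which in amber is 9.09% of its own charge. My reckoning gives where the flask stops, not a figure for 40 h.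

The forecast takes his side with 99.5% for amber, 99.5% for grey, and no change. Its ground: “Base seems not to enter the rate law”.

The flask gives 99.7% for amber and 99.7% for grey, so the trend is no change, with a change of 0.011 points.

    electrophile + nucleophile → acid set free + target (k = 77.0 L mol⁻¹ h⁻¹)
    nucleophile + acid set free ⇌ protonated nucleophile, settled at all times (K = 1400 L mol⁻¹)
    acid set free + free base ⇌ salt of the base, settled at all times (K = 15000 L mol⁻¹)
    electrophile + acid set free → side product (k = 2.40 L mol⁻¹ h⁻¹)
    acid set free + free base ⇌ idle adduct, settled at all times (K = 43.0 L mol⁻¹)
    acid set free + scavenger → scavenged by-product (k = 89.0 L mol⁻¹ h⁻¹)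

The base view keeps one region: the presence of free base, not its amount across these charges. Taking out the association of acid set free + free base to salt of the base moves the shown readings by 11 scatter units, root mean square. The spare of amber is 9.09% of its nucleophile charge, a share for the stop. At 40 h amber holds 9.06% of that charge free, beside 0.0362 mM of protonated nucleophile and 0.26% of its electrophile. A neighbour of amber with 0.660 equiv of nucleophile loses 0.440 from the charge, more than the spare. That makes a shortfall of 0.340, and the neighbour ends with 34.0% electrophile.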